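The ratio of Z to L falls from 2.4 equiv in Thursday's run to 1.20 equiv in the new flask, and you want to know what that does to D.

| flask | L | Z | remark | time |
|---|---|---|---|---|
| Thursday's | 0.024 M | 2.4 equiv | run made earlier |  |
| flask | 0.024 M | 1.20 equiv |  | 8.0 min |

Thursday's run (percent of the L charged)

| time / min | D / % | L / % |
|---|---|---|
| 0.200 | 3.3 | 84.0 |
| 0.333 | 3.7 | 82.4 |
| 0.500 | 7.7 | 79.2 |
| 0.833 | 11.5 | 74.1 |
| 1.33 | 18.2 | 66.5 |
| 2.50 | 34.3 | 52.3 |

(readings scatter by 0.5 percentage points)

- amount of D in percent of the L charged, at 50 s, 2.5 min, 5.0 min and 8.0 min

- given per volume of solution although it is solid: L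
- steps under discussion: J + Z <-> D + Q; L <-> J
- at the start none of L is in solution

Follow one molecule of L: it dissolves to J, then it meets Z. So you need two times, one for filling the dissolved pool and one for emptying it. Whatever has left the solid without being D is that pool, and D climbs in a nearly straight line, pseudo-zero-order in J:

pool at 2.50 min = 13.4%

rise of D, as a fraction of the charge = 0.137 min⁻¹

pool / rise = 0.980 min

This is the emptying time, the time the rise of D needs to use up one pool. The pool already reads 12.7% at 0.200 min, so filling takes about that long at most, which is shorter than emptying. The pool therefore stays nearly full, and D follows the emptying time.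

My own reckoning takes first order in Z and holds Z at its charge:

new emptying time = 1.96 min

D at 2.5 min = 17.1%

The forecast differs slightly, giving 5.5%, 16.5%, 31% and 45%, and it warns: "The reverse step is untested".

The new flask gives 6.07%, 17.6%, 30.8% and 40.6%.

    J + Z ⇌ D + Q (K = 2.56, k = 0.327 L mol⁻¹ s⁻¹)
    L ⇌ J, rate k2*(cs2 - [J]) while solid is left; crystals form when [J] > cs2 (solubility = 3.50 mM, k = 0.310 s⁻¹)

Up to 2.5 min, the new flask's emptying time reads 2.03 min against the 1.96 min carried over, while the relaxation half-life of J + Z and D + Q at 8.0 min is 1.17 min, short against that time. Averaged over 8.0 min, the emptying time of the new flask is 2.85 min. With twice the Z of the new flask, D stands at 69.3% at 8.0 min, and with J taken as in the new flask at that time this is a mean emptying time of 1.67 min.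

(The data were computed with made-up constants; the scatter is artificial.)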